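**Plan**

- Retrosynthesis: the oxirane C6–O bond is cut first (the C1 hydroxyl displaces a C6 sulfonate with inversion). The C1–O and C2–O bonds are cut next, together (syn-dihydroxylation of the trisubstituted alkene of a cis-3,6-diacyloxycyclohexa-1,4-diene). C4=C5 is then traced to a trans-dibromide and the two carbinols to the carbonyls of 2-(benzoyloxymethyl)-1,4-benzoquinone.
- Forward: the six-membered ring is the arene of 2,5-dimethoxybenzyl alcohol throughout. The only ring formed is the oxirane, closed in step 12.
- Feature used: in the target the oxygens on C1 and C2 are cis to each other and trans to the C3 benzoate and to the bond that C6 gives up on closure. Osmylation anti to two cis allylic oxygens (C3 and C6) delivers exactly this arrangement.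
- Stereochemistry: a lipase hydrolysis (step 6) fixes the absolute configuration in the racemic dibromodiol series. A Mitsunobu benzoylation (step 7) inverts C3 so that C3–O and C6–O become cis. The osmylation sets C1 and C2 from these two centres, and the SN2 closure inverts C6.

Key step: step 9

Convention: ring locants are those of the target (C1 carries C7H2OBz, C2 the carbinol, C3 the benzoate, C4=C5 the alkene, C6 the oxirane CH). β is the face of the oxirane oxygen in the target, α the opposite face. Racemates 5–7 are drawn as the enantiomer that is carried on.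

Assumption: borohydride reduction of the trans-dibromo-enedione is taken to follow the unsubstituted case, each hydroxyl ending trans to its neighbouring bromine, so that C3–OH and C6–OH are trans in 6.

**Step 1**
Reactants: 1 2,5-dimethoxybenzyl alcohol; 2 benzoyl chloride
Product: 3 2,5-dimethoxybenzyl benzoate
Conditions: BzCl, Et3N, DMAP (cat.), CH2Cl2, 0 °C → rt
Reagents that add atoms: none
Why: DMAP-catalysed O-acylation of the only hydroxyl installs the C7 benzoate of the target before the ring is dearomatised.

**Step 2**
Reactants: 3 2,5-dimethoxybenzyl benzoate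
Product: 4 2-(benzoyloxymethyl)-1,4-benzoquinone
Conditions: (NH4)2Ce(NO3)6 (2.5 equiv), MeCN/H2O, 0 °C
Reagents that add atoms: water, O
Why: Ceric ammonium nitrate oxidative demethylation of a hydroquinone dimethyl ether gives the p-quinone, and the benzylic benzoate is inert to Ce(IV).

**Step 3**
Reactants: 4 2-(benzoyloxymethyl)-1,4-benzoquinone
Product: 5 racemic trans-4,5-dibromo-1-(benzoyloxymethyl)cyclohex-1-ene-3,6-dione
Conditions: Br2 (1.0 equiv), CH2Cl2, −20 → 0 °C, dark
Reagents that add atoms: bromine, BrBr
Why: Electrophilic anti-addition of bromine to the unsubstituted C4=C5 bond (the CH2OBz-bearing C1=C2 bond is more hindered) gives the trans-dibromide, which masks C4=C5 and blocks tautomerisation to a hydroquinone during the reduction that follows.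

**Step 4**
Reactants: 5 racemic trans-dibromo-enedione
Product: 6 racemic all-trans 1-(benzoyloxymethyl)-4α,5β-dibromocyclohex-1-ene-3β,6α-diol
Conditions: NaBH4, Et2O/H2O, −10 °C
Reagents that add atoms: none
Why: Borohydride 1,2-reduction of both α-bromo enone carbonyls should, as for the unsubstituted dibromide, place each hydroxyl trans to its neighbouring bromine and so give the racemic diol with C3–OH and C6–OH on opposite faces.

**Step 5**
Reactants: 6 racemic all-trans dibromodiol
Product: 7 racemic 3β,6α-bis(methoxyacetate) of 6
Conditions: MeOCH2COCl (2.5 equiv), pyridine, DMAP (cat.), CH2Cl2, 0 °C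
Reagents that add atoms: methoxyacetyl chloride, COCC(Cl)=O
Why: Pyridine/DMAP acylation of both secondary alcohols gives a diester that lipases hydrolyse readily and whose remaining ester can later be removed beside benzoates.

**Step 6**
Reactants: 7 racemic bis(methoxyacetate)
Product: 8 (3R,4S,5S,6R)-3β-hydroxy-6α-(methoxyacetoxy)-4α,5β-dibromo-1-(benzoyloxymethyl)cyclohex-1-ene
Conditions: Burkholderia cepacia lipase (Amano PS), phosphate buffer pH 7.0/MTBE, 25 °C, stopped near half conversion; the unreacted enantiomeric diester is removed by chromatography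
Reagents that add atoms: none
Why: Lipase-catalysed kinetic resolution by ester hydrolysis. Kazlauskas' rule predicts fast cleavage of the ester on the (R)-carbinol flanked by the large CHBr and the medium vinyl CH (C3 of the enantiomer drawn), while the C6 ester next to the substituted alkene carbon and the benzoate are poor substrates. This step sets the absolute configuration and frees only C3–OH; the sense of resolution is to be confirmed on 8 by Mosher analysis.

**Step 7**
Reactants: 8 3β-alcohol; 9 benzoic acid
Product: 10 3α-benzoyloxy-6α-(methoxyacetoxy)-4α,5β-dibromo-1-(benzoyloxymethyl)cyclohex-1-ene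
Conditions: PhCO2H, PPh3, DIAD (betaine preformed), toluene, −20 → 0 °C
Reagents that add atoms: none
Why: Mitsunobu esterification of a secondary allylic alcohol: benzoate displaces the activated C3 oxygen with inversion, turning the trans-3,6 into the cis-3,6 dioxygen pattern, and SN2′ attack would have to occur at the fully substituted C1 and is disfavoured.

**Step 8**
Reactants: 10 dibromo diester
Product: 11 cis-3α-benzoyloxy-6α-(methoxyacetoxy)-1-(benzoyloxymethyl)cyclohexa-1,4-diene
Conditions: activated Zn dust, THF/AcOH (20:1), 0 °C, short contact; cold NaHCO3 work-up, used at once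
Reagents that add atoms: none
Why: Zinc-induced reductive anti-elimination of the vicinal trans-dibromide restores C4=C5 at 0 °C without touching a stereocentre, under conditions mild enough to keep the bis-allylic diester from aromatising by 1,4-elimination.

**Step 9**
Reactants: 11 cis-3,6-diacyloxy-1,4-diene
Product: 13 1-(benzoyloxymethyl)-3α-benzoyloxy-6α-(methoxyacetoxy)cyclohex-4-ene-1β,2β-diol, via cyclic osmate ester 12 (not isolated)
Conditions: K2OsO2(OH)4 (2 mol %), (DHQ)2PHAL (5 mol %), NMO (1.2 equiv), acetone/H2O 10:1, 0 °C; aq Na2SO3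
Reagents that add atoms: osmium tetroxide (formed from K2OsO2(OH)4 and NMO), O=[Os](=O)(=O)=O; N-methylmorpholine N-oxide, C[N+]1([O-])CCOCC1; water, O
Why: The ligated osmium(VIII) oxide adds across C1=C2 in a concerted [3+2] step to give the osmate ester 12, which is hydrolysed to the cis-diol while NMO returns osmium(VI) to osmium(VIII). The closest known reaction is the catalytic (Upjohn/Sharpless) syn-dihydroxylation of cyclohexenes anti to an allylic oxygen substituent, the rule used throughout conduritol chemistry. No ring of the product is closed. Both new stereocentres, C1 and C2, are controlled by the two allylic acyloxy groups at C3 and C6, which lie on the α face and reinforce each other, so both C–O bonds should form on the β face, cis to each other and trans to the C3 and C6 oxygens. The step also needs site selectivity for C1=C2 over C4=C5: the trisubstituted alkene is the more highly substituted one, and the phthalazine ligand accelerates trisubstituted alkenes far more than cis-disubstituted ones, while its own face preference (CH2OBz in the south-west quadrant of the Sharpless mnemonic, attack from below) coincides with the substrate bias. Cold, near-neutral conditions keep the bis-allylic diester from aromatising and the methoxyacetate from hydrolysing.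

**Step 10**
Reactants: 13 1β,2β-diol
Product: 14 2β-O-tert-butyldimethylsilyl ether of 13
Conditions: TBSOTf (1.1 equiv), 2,6-lutidine, CH2Cl2, −78 → −40 °C
Reagents that add atoms: tert-butyldimethylsilyl triflate, CC(C)(C)[Si](C)(C)OS(=O)(=O)C(F)(F)F
Why: Silylation of the only secondary hydroxyl (the tertiary C1–OH does not react with one equivalent at low temperature) masks C2–OH, so that it can be neither sulfonylated nor take up the C3 benzoyl group under the base of step 12.

**Step 11**
Reactants: 14 2β-silyl ether 6α-methoxyacetate
Product: 15 1-(benzoyloxymethyl)-3α-benzoyloxy-2β-(tert-butyldimethylsilyloxy)cyclohex-4-ene-1β,6α-diol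
Conditions: Yb(OTf)3 (20 mol %), MeOH, 0 °C → rt
Reagents that add atoms: none
Why: Lanthanide-catalysed methanolysis in which chelation by the α-methoxy ester activates only the methoxyacetate, so the two benzoates and the TBS ether should stay in place and C6–OH is freed with retention.

**Step 12**
Reactants: 15 1β,6α-diol
Product: 17 2β-O-tert-butyldimethylsilyl ether of the target (1β,6β-oxirane), via allylic mesylate 16 (not isolated)
Conditions: Ms2O (1.2 equiv), Et3N, CH2Cl2, −20 °C; then DBU, 0 °C → rt
Reagents that add atoms: none
Why: Mesylation of the only free secondary alcohol, then intramolecular Williamson etherification (3-exo-tet) by the trans, antiperiplanar tertiary C1 oxygen inverts C6 and closes the cis-fused oxirane on the β face; the anhydride is used so that no chloride can displace the allylic mesylate.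

**Step 13**
Reactants: 17 silyl-protected oxirane
Product: 18 [(1S,2S,3R,6R)-3-(benzoyloxy)-2-hydroxy-7-oxabicyclo[4.1.0]hept-4-en-1-yl]methyl benzoate
Conditions: HF·pyridine, pyridine, THF, 0 °C → rt
Reagents that add atoms: none
Why: Fluoride cleavage of the silyl ether under buffered, non-basic conditions should free C2–OH without opening the vinyl oxirane and without C3→C2 benzoyl migration.

**Compound list**

1 | 2,5-dimethoxybenzyl alcohol | COc1ccc(OC)c(CO)c1 | starting material
2 | benzoyl chloride | O=C(Cl)c1ccccc1 | starting material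
3 | 2,5-dimethoxybenzyl benzoate | COc1ccc(OC)c(COC(=O)c2ccccc2)c1 | intermediate
4 | 2-(benzoyloxymethyl)-1,4-benzoquinone | O=C(OCC1=CC(=O)C=CC1=O)c1ccccc1 | intermediate
5 | racemic trans-4α,5β-dibromo-1-(benzoyloxymethyl)cyclohex-1-ene-3,6-dione | O=C(OCC1=CC(=O)[C@H](Br)[C@@H](Br)C1=O)c1ccccc1 | intermediate
6 | racemic 1-(benzoyloxymethyl)-4α,5β-dibromocyclohex-1-ene-3β,6α-diol | O=C(OCC1=C[C@@H](O)[C@H](Br)[C@@H](Br)[C@@H]1O)c1ccccc1 | intermediate
7 | racemic 3β,6α-bis(methoxyacetate) of 6 | O=C(OCC1=C[C@@H](OC(=O)COC)[C@H](Br)[C@@H](Br)[C@@H]1OC(=O)COC)c1ccccc1 | intermediate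
8 | (3R,4S,5S,6R)-3β-hydroxy-6α-(methoxyacetoxy)-4α,5β-dibromo-1-(benzoyloxymethyl)cyclohex-1-ene | O=C(OCC1=C[C@@H](O)[C@H](Br)[C@@H](Br)[C@@H]1OC(=O)COC)c1ccccc1 | intermediate
9 | benzoic acid | O=C(O)c1ccccc1 | starting material
10 | 3α-benzoyloxy-6α-(methoxyacetoxy)-4α,5β-dibromo-1-(benzoyloxymethyl)cyclohex-1-ene | O=C(OCC1=C[C@H](OC(=O)c2ccccc2)[C@H](Br)[C@@H](Br)[C@@H]1OC(=O)COC)c1ccccc1 | intermediate
11 | cis-3α-benzoyloxy-6α-(methoxyacetoxy)-1-(benzoyloxymethyl)cyclohexa-1,4-diene | O=C(OCC1=C[C@H](OC(=O)c2ccccc2)C=C[C@@H]1OC(=O)COC)c1ccccc1 | intermediate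
12 | cyclic 1β,2β-osmate(VI) ester of 13 | O=C(OC[C@@]1(O2)[C@@H](OC(=O)COC)C=C[C@@H](OC(=O)c3ccccc3)[C@@H]1O[Os]2(=O)=O)c1ccccc1 | intermediate
13 | 1-(benzoyloxymethyl)-3α-benzoyloxy-6α-(methoxyacetoxy)cyclohex-4-ene-1β,2β-diol | O=C(OC[C@@]1(O)[C@@H](OC(=O)COC)C=C[C@@H](OC(=O)c2ccccc2)[C@@H]1O)c1ccccc1 | intermediate
14 | 2β-O-TBS ether of 13 | O=C(OC[C@@]1(O)[C@@H](OC(=O)COC)C=C[C@@H](OC(=O)c2ccccc2)[C@@H]1O[Si](C)(C)C(C)(C)C)c1ccccc1 | intermediate
15 | 1-(benzoyloxymethyl)-3α-benzoyloxy-2β-(TBS-oxy)cyclohex-4-ene-1β,6α-diol | O=C(OC[C@@]1(O)[C@@H](O)C=C[C@@H](OC(=O)c2ccccc2)[C@@H]1O[Si](C)(C)C(C)(C)C)c1ccccc1 | intermediate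
16 | 6α-methanesulfonate of 15 | O=C(OC[C@@]1(O)[C@@H](OS(C)(=O)=O)C=C[C@@H](OC(=O)c2ccccc2)[C@@H]1O[Si](C)(C)C(C)(C)C)c1ccccc1 | intermediate
17 | 2β-O-TBS ether of the target | O=C(OC[C@@]12O[C@@H]1C=C[C@@H](OC(=O)c1ccccc1)[C@@H]2O[Si](C)(C)C(C)(C)C)c1ccccc1 | intermediate
18 | [(1S,2S,3R,6R)-3-(benzoyloxy)-2-hydroxy-7-oxabicyclo[4.1.0]hept-4-en-1-yl]methyl benzoate | O=C(OC[C@@]12O[C@@H]1C=C[C@@H](OC(=O)c1ccccc1)[C@@H]2O)c1ccccc1 | target

Total step count: 13
Longest linear sequence: 13 steps (1 → 18)

**Steps most likely to fail**

Step 9. What may go wrong is competing oxidation of C4=C5, over-oxidation, or loss of the diene through 1,4-elimination to an arene during steps 8 and 9. The fallback reverses the order of unmasking and oxidation. Starting from 10, the C1=C2 bond, then the only alkene, is dihydroxylated with K2OsO2(OH)4/NMO anti to the C3 and C6 esters to give the dibromo diol F1. Zinc dust in THF/AcOH at 0 °C then removes the two bromines and gives 13, where the route is rejoined. The labile diene 11 is never formed.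

Step 7. What may go wrong is erosion of the inversion through participation of the antiperiplanar C4 bromine (leading to retention), or elimination of the activated alcohol. The fallback carries out the inversion at C3 by an oxirane opening. From 8, DBU in CH2Cl2 closes the trans-bromohydrin to the 3β,4β-oxirane F2. Benzoic acid 9, buffered with a catalytic amount of its tetrabutylammonium salt, opens the vinyl oxirane at the allylic C3 with inversion to the 3α-benzoate 4β-alcohol F3. This is mesylated at once (Ms2O, pyridine) to the 4β-mesylate F4. Zinc dust then eliminates the 4-mesylate/5-bromide pair reductively and gives 11.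

Step 6. What may go wrong is insufficient discrimination by the lipase between the enantiomers or between the C3 and C6 esters, or slow loss of the C7 benzoate. The fallback resolves through a covalently bound chiral acid. From racemic 6, a Mitsunobu reaction with one equivalent of 9 esterifies the less hindered C3 hydroxyl with inversion to the cis hydroxy benzoate F5 (racemic at this point). Esterification of its C6 hydroxyl with (S)-O-methylmandelic acid (DCC, DMAP) gives two diastereomers. The one with the ring configuration of 10, the (S)-O-methylmandelate F6, is separated by chromatography or crystallisation. Yb(OTf)3 in methanol removes the α-methoxy ester and returns the cis hydroxy benzoate F5 as a single enantiomer, and methoxyacetyl chloride/pyridine converts it into 10.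

**Further compounds**

F1 | step 9 | 1-(benzoyloxymethyl)-3α-benzoyloxy-4α,5β-dibromo-6α-(methoxyacetoxy)cyclohexane-1β,2β-diol | O=C(OC[C@@]1(O)[C@@H](OC(=O)COC)[C@H](Br)[C@@H](Br)[C@@H](OC(=O)c2ccccc2)[C@@H]1O)c1ccccc1
F2 | step 7 | 3β,4β-epoxy-5β-bromo-6α-(methoxyacetoxy)-1-(benzoyloxymethyl)cyclohex-1-ene | O=C(OCC1=C[C@H]2O[C@H]2[C@@H](Br)[C@@H]1OC(=O)COC)c1ccccc1
F3 | step 7 | 3α-benzoyloxy-4β-hydroxy-5β-bromo-6α-(methoxyacetoxy)-1-(benzoyloxymethyl)cyclohex-1-ene | O=C(OCC1=C[C@H](OC(=O)c2ccccc2)[C@@H](O)[C@@H](Br)[C@@H]1OC(=O)COC)c1ccccc1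
F4 | step 7 | 4β-methanesulfonate of F3 | O=C(OCC1=C[C@H](OC(=O)c2ccccc2)[C@@H](OS(C)(=O)=O)[C@@H](Br)[C@@H]1OC(=O)COC)c1ccccc1
F5 | step 6 | 3α-benzoyloxy-4α,5β-dibromo-6α-hydroxy-1-(benzoyloxymethyl)cyclohex-1-ene (first racemic, then single enantiomer as drawn) | O=C(OCC1=C[C@H](OC(=O)c2ccccc2)[C@H](Br)[C@@H](Br)[C@@H]1O)c1ccccc1
F6 | step 6 | 6α-[(S)-2-methoxy-2-phenylacetate] of F5 | O=C(OCC1=C[C@H](OC(=O)c2ccccc2)[C@H](Br)[C@@H](Br)[C@@H]1OC(=O)[C@@H](OC)c1ccccc1)c1ccccc1
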